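**Plan**

- Retrosynthesis: remove the C6 acetate; open the C4–O–C5 oxirane at C5–O to a C4 carbinol and C5 mesylate; take the C5 carbinol back to a ketone; reconnect C5–C10 across the ten-membered ring to a trans-decalin 1-mesylate. Ring B is then cut at C8–O/C7–H (hydroboration), C7–isopropyl (cross-coupling), C6–O/C5–O (osmylation) and C4–CH3 (methyllithium), back to (R)-Wieland–Miescher ketone.
- Enabling feature: the (E)-C1=C10 alkene (methyl on C10) faces the oxirane carbon C5 across the ten-membered ring. A C5–C10 bond turns that ring into rings A and B of a trans-decalin in which a C5 alkoxide, the C5–C10 bond and an equatorial C1 sulfonate are antiperiplanar.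
- Forward order: both six-membered rings come with the starting ketone; the ten-membered ring appears in step 18 by cleavage of the ring-fusion bond; the oxirane is closed last (3-exo-tet).
- Stereochemistry: C10 comes from (R)-Wieland–Miescher ketone. C1, C4, C5, C6, C7 and C8 of the decalin are set by reagent approach anti to the axial C10 methyl. C5 of the ten-membered ring is set by hydride addition to the open face of an acetal-bridged ketone, then inverted on oxirane closure. The alkene geometry follows from the antiperiplanar fragmentation.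

Key step: step 18

Remark: ring atoms are numbered C1–C10 as in the target (C10 carries the ring methyl, C4 the carbinol methyl, C7 the isopropyl group). In the decalins β is the face of the C10 methyl, ring A is C1–C5/C10 and ring B is C5–C10. The target is read as (1(10)E,4S,5R,6R,7R,8S), with C3 and C6 cis on the oxirane.

**Route**

Step 1
Reactants: 1 (R)-Wieland–Miescher ketone (C1 ketone, C5=C6–C7=O enone, C10 methyl)
Product: 2 (4aR,5R)-5-hydroxy-4a-methyl-4,4a,5,6,7,8-hexahydronaphthalen-2(3H)-one (1β-hydroxy enone)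
Conditions: NaBH4 (0.3 equiv), EtOH, −10 °C
Reagents that add atoms: none
Why: Chemoselective borohydride reduction of the saturated C1 ketone beside the less electrophilic enone, with hydride adding anti to the angular C10 methyl so that the 1β (equatorial, cis to the methyl) alcohol results.

Step 2
Reactants: 2 1β-hydroxy enone; 3 ethylene glycol
Product: 4 7,7-ethylenedioxy-10β-methyl-Δ4-octalin-1β-ol (dioxolane on C7, alkene C4=C5)
Conditions: ethylene glycol, TsOH·H2O (cat.), benzene, reflux (Dean–Stark)
Reagents that add atoms: ethylene glycol, OCCO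
Why: Acid-catalysed ketalisation of the enone carbonyl, which runs through the dienol ether and therefore leaves the double bond out of conjugation at C4=C5, as is general for ring-fused cyclohexenones of this type.

Step 3
Reactants: 4 ketal alcohol; 5 benzyl bromide
Product: 6 1β-benzyloxy-7,7-ethylenedioxy-10β-methyl-Δ4-octalin
Conditions: NaH, BnBr, Bu4NI (cat.), THF, 0 °C → rt
Reagents that add atoms: benzyl bromide, BrCc1ccccc1
Why: Williamson etherification of the secondary alkoxide; benzyl is chosen because it survives every acid, base, oxidant and hydride up to step 15 and leaves by hydrogenolysis at a stage that has no alkene.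

Step 4
Reactants: 6 benzyl ether
Product: 7 1β-benzyloxy-4α,5α-epoxy-7,7-ethylenedioxy-10β-methyldecalin
Conditions: mCPBA, CH2Cl2, 0 °C
Reagents that add atoms: meta-chloroperoxybenzoic acid, OOC(=O)c1cccc(Cl)c1
Why: Prilezhaev epoxidation of the electron-rich trisubstituted alkene from the α face, anti to the axial C10 methyl; both new stereocentres are erased again in steps 5 and 6, so any β-epoxide would converge on the same enone.

Step 5
Reactants: 7 epoxide
Product: 8 1β-benzyloxy-7,7-ethylenedioxy-10β-methyl-Δ5-octalin-4α-ol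
Conditions: Et2Al(TMP) (from Et2AlCl and lithium 2,2,6,6-tetramethylpiperidide), toluene, 0 °C
Reagents that add atoms: none
Why: Aluminium amide-mediated isomerisation of an epoxide to an allylic alcohol, in which the amide removes a C6 hydrogen syn to the oxirane (C6 is the only hydrogen-bearing carbon on the fully substituted oxirane carbon and is cis to the oxirane hydrogen) while the tertiary C5–O bond breaks, so oxygen stays on C4 and the alkene moves to C5=C6.

Step 6
Reactants: 8 allylic alcohol
Product: 9 1β-benzyloxy-7,7-ethylenedioxy-10β-methyl-Δ5-octalin-4-one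
Conditions: Dess–Martin periodinane, CH2Cl2, rt
Reagents that add atoms: none
Why: Dess–Martin oxidation of the secondary allylic alcohol to the conjugated enone under neutral conditions that leave the dioxolane untouched.

Step 7
Reactants: 9 enone; 10 methyllithium
Product: 11 1β-benzyloxy-7,7-ethylenedioxy-4α,10β-dimethyl-Δ5-octalin-4β-ol
Conditions: MeLi, THF, −78 °C
Reagents that add atoms: methyllithium, [Li]C
Why: 1,2-Addition of the organolithium to the enone carbonyl from the α (equatorial) side, because axial approach is blocked by the 1,3-related axial C10 methyl, which sets C4 with methyl α and hydroxyl β.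

Step 8
Reactants: 11 tertiary allylic alcohol
Product: 12 1β-benzyloxy-7,7-ethylenedioxy-4α,10β-dimethyl-trans-decalin-4β,5α,6α-triol
Conditions: OsO4 (cat.), N-methylmorpholine N-oxide, acetone–H2O, rt
Reagents that add atoms: N-methylmorpholine N-oxide, C[N+]1([O-])CCOCC1; water, O
Why: Catalytic osmium tetroxide syn-dihydroxylation of C5=C6 from the α face, anti to both the allylic C4 hydroxyl and the C10 methyl, sets C5 (hydroxyl α, trans to the C10 methyl) and gives the 6α alcohol that steps 9 and 10 correct.

Step 9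
Reactants: 12 triol
Product: 13 1β-benzyloxy-7,7-ethylenedioxy-4β,5α-dihydroxy-4α,10β-dimethyl-trans-decalin-6-one
Conditions: Dess–Martin periodinane, CH2Cl2, rt
Reagents that add atoms: none
Why: Dess–Martin oxidation of the only secondary hydroxyl (C6) to the α-hydroxy ketone; the tertiary C4 and C5 alcohols cannot be oxidised and this reagent is not expected to cleave the glycol.

Step 10
Reactants: 13 hydroxy ketone
Product: 14 1β-benzyloxy-7,7-ethylenedioxy-4α,10β-dimethyl-trans-decalin-4β,5α,6β-triol
Conditions: NaBH4, MeOH, 0 °C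
Reagents that add atoms: none
Why: Borohydride reduction of the C6 ketone from the α face, the β face being closed by the syn-axial C10 methyl and C4 hydroxyl, gives the axial 6β alcohol (the outcome known for 5α-hydroxy-6-oxo steroids).

Step 11
Reactants: 14 triol ketal; 15 2,2-dimethoxypropane
Product: 17 1β-benzyloxy-5α-hydroxy-4β,6β-(isopropylidenedioxy)-4α,10β-dimethyl-trans-decalin-7-one, via acetonide ketal 16 (not isolated)
Conditions: 2,2-dimethoxypropane, TsOH·H2O (cat.), acetone, rt
Reagents that add atoms: 2,2-dimethoxypropane, COC(C)(C)OC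
Why: Acid-catalysed acetal exchange in which the syn-diaxial C4 and C6 hydroxyls close a 1,3-dioxane (isopropylidene acetal) while the dioxolane is passed on to acetone (transketalisation); the C5 hydroxyl is trans-diaxial to both neighbours, cannot be bridged and stays free.

Step 12
Reactants: 17 acetonide ketone; 18 N-phenylbis(trifluoromethanesulfonimide)
Product: 20 1β-benzyloxy-5α-hydroxy-4β,6β-(isopropylidenedioxy)-4α,10β-dimethyl-Δ7-octalin-7-yl trifluoromethanesulfonate, via dilithium alkoxide enolate 19 (not isolated)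
Conditions: LiN(SiMe3)2 (2.2 equiv), THF, −78 °C; then PhNTf2, −78 → 0 °C
Reagents that add atoms: N-phenylbis(trifluoromethanesulfonimide), O=S(=O)(N(c1ccccc1)S(=O)(=O)C(F)(F)F)C(F)(F)F
Why: Kinetic enolisation and O-sulfonylation of the enolate, in which the amide base takes the axial C8 hydrogen (the C6 hydrogen is equatorial and lies near the carbonyl plane) and the lithium C5 alkoxide is too hindered to be triflated.

Step 13
Reactants: 20 enol triflate; 21 isopropylmagnesium chloride
Product: 22 1β-benzyloxy-7-isopropyl-4β,6β-(isopropylidenedioxy)-4α,10β-dimethyl-Δ7-octalin-5α-ol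
Conditions: iPrMgCl (2.5 equiv), Fe(acac)3 (5 mol %), THF–NMP, −30 → 0 °C
Reagents that add atoms: isopropylmagnesium chloride, CC(C)[Mg]Cl
Why: Iron-catalysed Kumada-type cross-coupling of the enol triflate with the secondary alkyl Grignard reagent, which exchanges C–OTf for C–isopropyl without moving the alkene and tolerates the magnesium alkoxide at C5.

Step 14
Reactants: 22 isopropyl alkene
Product: 24 1β-benzyloxy-7β-isopropyl-4β,6β-(isopropylidenedioxy)-4α,10β-dimethyl-trans-decalin-5α,8α-diol, via C8 alkylborane 23 (not isolated)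
Conditions: BH3·THF, THF, 0 °C → rt; then NaOH, H2O2, 0 °C
Reagents that add atoms: borane (BH3·THF), B; hydrogen peroxide, OO
Why: Hydroboration–oxidation, in which syn anti-Markovnikov addition of H–B from the α face (anti to the allylic C6 oxygen, the acetal and the C10 methyl) puts boron on C8 and hydrogen on C7, and oxidation with retention gives the 8α alcohol trans to the equatorial 7β isopropyl group.

Step 15
Reactants: 24 diol; 25 benzoyl chloride
Product: 26 8α-benzoate of 24 (1β-benzyloxy-8α-benzoyloxy-7β-isopropyl-4β,6β-(isopropylidenedioxy)-4α,10β-dimethyl-trans-decalin-5α-ol)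
Conditions: BzCl, pyridine, DMAP (cat.), CH2Cl2, 0 °C → rt
Reagents that add atoms: benzoyl chloride, O=C(Cl)c1ccccc1
Why: DMAP-catalysed acylation of the secondary equatorial C8 hydroxyl, the tertiary C5 hydroxyl being unreactive; this benzoate is the one found in the target.

Step 16
Reactants: 26 benzyl ether benzoate
Product: 27 8α-benzoyloxy-7β-isopropyl-4β,6β-(isopropylidenedioxy)-4α,10β-dimethyl-trans-decalin-1β,5α-diol
Conditions: H2 (1 atm), Pd(OH)2/C, EtOAc, rt
Reagents that add atoms: none
Why: Hydrogenolysis of the benzyl ether over palladium at a stage where the molecule has no alkene and the benzoate, acetal and tertiary alcohol are inert.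

Step 17
Reactants: 27 diol; 28 methanesulfonyl chloride
Product: 29 1β-methanesulfonate of 27 (trans-decalin with C5 hydroxyl α-axial, C10 methyl β-axial, C1 mesylate β-equatorial)
Conditions: MsCl, Et3N, CH2Cl2, 0 °C
Reagents that add atoms: methanesulfonyl chloride, CS(=O)(=O)Cl
Why: Sulfonylation of the secondary equatorial C1 alcohol (via sulfene), the tertiary C5 hydroxyl being unreactive.

Step 18
Reactants: 29 decalin hydroxy mesylate
Product: 31 (E)-8-benzoyloxy-7-isopropyl-4,6-(isopropylidenedioxy)-4,10-dimethylcyclodec-1(10)-en-5-one (configurations at C4, C6, C7, C8 as in 29), via potassium C5 alkoxide 30 (not isolated)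
Conditions: KH (1.1 equiv), THF, 0 °C → rt
Reagents that add atoms: none
Why: The base deprotonates the tertiary C5 hydroxyl, and in the rigid trans-decalin an oxygen lone pair of the axial C5–O−, the C5–C10 ring-fusion bond and the equatorial C1–OMs bond are antiperiplanar, so C5=O forms, C5–C10 breaks, C1=C10 forms and mesylate leaves in one concerted event. This is a Grob fragmentation of a cyclic 1,3-diol monosulfonate, the known route from 1-sulfonyloxy-decalin ring-fusion alcohols to (E)-cyclodecenones. No ring is closed by bond formation: the ten-membered ring arises by cleavage of the bond shared by rings A and B, so no cyclisation mode applies and the medium-ring strain is paid for by the new C=O and C=C bonds. No sp3 stereocentre is created; the alkene is E because C2 and C9 are anti about C1–C10 in the chair–chair decalin, and C4, C6, C7 and C8 are carried over unchanged. The step needs fragmentation to win over elimination, substitution and acyl transfer, and the substrate secures this: the equatorial mesylate has no antiperiplanar hydrogen, C1 is neopentylic, the C4 and C6 oxygens are tied in the acetal (no α-ketol shift in the product), the benzoate has no α-hydrogen, and only a slight excess of a non-nucleophilic base is used so that H6 next to the new ketone is not epimerised.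

Step 19
Reactants: 31 bridged cyclodecenone
Product: 32 (E)-8-benzoyloxy-7-isopropyl-4,6-(isopropylidenedioxy)-4,10-dimethylcyclodec-1(10)-en-5-ol, C5 hydroxyl syn to O4 and O6
Conditions: NaBH4, MeOH–THF, −20 °C
Reagents that add atoms: none
Why: Borohydride reduction of the C5 ketone, in which the dioxanone ring of 31 holds C3 and C7 equatorial so that the acetal carbon and the C1=C10 loop both lie over one face of the carbonyl; hydride adds from the other face (flanked only by the C4 methyl and H6) and the new hydroxyl comes out syn to O4 and O6, as the oxirane closure requires.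

Step 20
Reactants: 32 C5 alcohol; 28 methanesulfonyl chloride
Product: 33 C5 methanesulfonate of 32
Conditions: MsCl, Et3N, DMAP (cat.), CH2Cl2, 0 °C
Reagents that add atoms: methanesulfonyl chloride, CS(=O)(=O)Cl
Why: Sulfonylation of the only free hydroxyl under sulfene conditions, which are the least sensitive to steric hindrance.

Step 21
Reactants: 33 acetonide mesylate
Product: 34 (E)-8-benzoyloxy-4,6-dihydroxy-7-isopropyl-4,10-dimethylcyclodec-1(10)-en-5-yl methanesulfonate
Conditions: PPTS (cat.), MeOH, rt
Reagents that add atoms: none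
Why: Acid-catalysed transacetalisation to methanol removes the strained isopropylidene acetal (axial methyl on C4) under conditions too mild to ionise the secondary mesylate or protonate the alkene.

Step 22
Reactants: 34 diol mesylate; 35 acetic anhydride
Product: 36 6-acetate of 34 ((E)-6-acetoxy-8-benzoyloxy-4-hydroxy-7-isopropyl-4,10-dimethylcyclodec-1(10)-en-5-yl methanesulfonate)
Conditions: Ac2O, pyridine, DMAP (cat.), CH2Cl2, 0 °C
Reagents that add atoms: acetic anhydride, CC(=O)OC(C)=O
Why: DMAP-catalysed acetylation of the secondary C6 hydroxyl, the tertiary C4 hydroxyl being unreactive under these conditions.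

Step 23
Reactants: 36 hydroxy mesylate diester
Product: 38 (1(10)E,4S,5R,6R,7R,8S)-6-acetoxy-8-benzoyloxy-4,5-epoxygermacr-1(10)-ene (CNP0112246.1), via sodium C4 alkoxide 37 (not isolated)
Conditions: NaH (1.1 equiv), THF, 0 °C
Reagents that add atoms: none
Why: Intramolecular Williamson etherification (3-exo-tet) in which the C4 alkoxide displaces the C5 mesylate from the rear with inversion at C5, giving the 4S,5R oxirane with C3 and C6 cis; irreversible deprotonation by a non-nucleophilic hydride at low temperature is meant to leave both esters in place.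

**Compound list**

1 | (R)-Wieland–Miescher ketone, (8aR)-8a-methyl-3,4,8,8a-tetrahydronaphthalene-1,6(2H,7H)-dione | C[C@@]12CCC(=O)C=C1CCCC2=O | starting material
2 | (4aR,5R)-5-hydroxy-4a-methyl-4,4a,5,6,7,8-hexahydronaphthalen-2(3H)-one | C[C@@]12CCC(=O)C=C1CCC[C@H]2O | intermediate
3 | ethylene glycol | OCCO | starting material
4 | 7,7-ethylenedioxy-10β-methyl-Δ4-octalin-1β-ol | C[C@@]12CCC3(OCCO3)CC1=CCC[C@H]2O | intermediate
5 | benzyl bromide | BrCc1ccccc1 | starting material
6 | 1β-benzyloxy-7,7-ethylenedioxy-10β-methyl-Δ4-octalin | C[C@@]12CCC3(OCCO3)CC1=CCC[C@H]2OCc4ccccc4 | intermediate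
7 | 1β-benzyloxy-4α,5α-epoxy-7,7-ethylenedioxy-10β-methyldecalin | C[C@@]12CCC3(OCCO3)C[C@]15O[C@@H]5CC[C@H]2OCc4ccccc4 | intermediate
8 | 1β-benzyloxy-7,7-ethylenedioxy-10β-methyl-Δ5-octalin-4α-ol | C[C@@]12CCC3(OCCO3)C=C1[C@H](O)CC[C@H]2OCc4ccccc4 | intermediate
9 | 1β-benzyloxy-7,7-ethylenedioxy-10β-methyl-Δ5-octalin-4-one | C[C@@]12CCC3(OCCO3)C=C1C(=O)CC[C@H]2OCc4ccccc4 | intermediate
10 | methyllithium | [Li]C | starting material
11 | 1β-benzyloxy-7,7-ethylenedioxy-4α,10β-dimethyl-Δ5-octalin-4β-ol | C[C@@]12CCC3(OCCO3)C=C1[C@@](C)(O)CC[C@H]2OCc4ccccc4 | intermediate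
12 | 1β-benzyloxy-7,7-ethylenedioxy-4α,10β-dimethyl-trans-decalin-4β,5α,6α-triol | C[C@@]12CCC3(OCCO3)[C@H](O)[C@@]1(O)[C@@](C)(O)CC[C@H]2OCc4ccccc4 | intermediate
13 | 1β-benzyloxy-7,7-ethylenedioxy-4β,5α-dihydroxy-4α,10β-dimethyl-trans-decalin-6-one | C[C@@]12CCC3(OCCO3)C(=O)[C@@]1(O)[C@@](C)(O)CC[C@H]2OCc4ccccc4 | intermediate
14 | 1β-benzyloxy-7,7-ethylenedioxy-4α,10β-dimethyl-trans-decalin-4β,5α,6β-triol | C[C@@]12CCC3(OCCO3)[C@@H](O)[C@@]1(O)[C@@](C)(O)CC[C@H]2OCc4ccccc4 | intermediate
15 | 2,2-dimethoxypropane | COC(C)(C)OC | starting material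
16 | 4β,6β-O-isopropylidene acetal of 14, C7 dioxolane still in place (not isolated) | CC1(C)O[C@@H]2C5(OCCO5)CC[C@@]3(C)[C@H](OCc4ccccc4)CC[C@](C)(O1)[C@]23O | intermediate
17 | 1β-benzyloxy-5α-hydroxy-4β,6β-(isopropylidenedioxy)-4α,10β-dimethyl-trans-decalin-7-one | CC1(C)O[C@@H]2C(=O)CC[C@@]3(C)[C@H](OCc4ccccc4)CC[C@](C)(O1)[C@]23O | intermediate
18 | N-phenylbis(trifluoromethanesulfonimide) | O=S(=O)(N(c1ccccc1)S(=O)(=O)C(F)(F)F)C(F)(F)F | starting material
19 | dilithium salt of 17, C5 alkoxide and C7(=C8) enolate (not isolated) | CC1(C)O[C@@H]2C(O[Li])=CC[C@@]3(C)[C@H](OCc4ccccc4)CC[C@](C)(O1)[C@]23O[Li] | intermediate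
20 | 1β-benzyloxy-5α-hydroxy-4β,6β-(isopropylidenedioxy)-4α,10β-dimethyl-Δ7-octalin-7-yl trifluoromethanesulfonate | CC1(C)O[C@@H]2C(OS(=O)(=O)C(F)(F)F)=CC[C@@]3(C)[C@H](OCc4ccccc4)CC[C@](C)(O1)[C@]23O | intermediate
21 | isopropylmagnesium chloride | CC(C)[Mg]Cl | starting material
22 | 1β-benzyloxy-7-isopropyl-4β,6β-(isopropylidenedioxy)-4α,10β-dimethyl-Δ7-octalin-5α-ol | CC1(C)O[C@@H]2C(C(C)C)=CC[C@@]3(C)[C@H](OCc4ccccc4)CC[C@](C)(O1)[C@]23O | intermediate
23 | 8α-boryl adduct of 22, drawn as C8–BH2 with C5–O–BH2 (not isolated) | CC1(C)O[C@@H]2[C@H](C(C)C)[C@@H](B)C[C@@]3(C)[C@H](OCc4ccccc4)CC[C@](C)(O1)[C@]23OB | intermediate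
24 | 1β-benzyloxy-7β-isopropyl-4β,6β-(isopropylidenedioxy)-4α,10β-dimethyl-trans-decalin-5α,8α-diol | CC1(C)O[C@@H]2[C@H](C(C)C)[C@@H](O)C[C@@]3(C)[C@H](OCc4ccccc4)CC[C@](C)(O1)[C@]23O | intermediate
25 | benzoyl chloride | O=C(Cl)c1ccccc1 | starting material
26 | 1β-benzyloxy-8α-benzoyloxy-7β-isopropyl-4β,6β-(isopropylidenedioxy)-4α,10β-dimethyl-trans-decalin-5α-ol | CC1(C)O[C@@H]2[C@H](C(C)C)[C@@H](OC(=O)c5ccccc5)C[C@@]3(C)[C@H](OCc4ccccc4)CC[C@](C)(O1)[C@]23O | intermediate
27 | 8α-benzoyloxy-7β-isopropyl-4β,6β-(isopropylidenedioxy)-4α,10β-dimethyl-trans-decalin-1β,5α-diol | CC1(C)O[C@@H]2[C@H](C(C)C)[C@@H](OC(=O)c4ccccc4)C[C@@]3(C)[C@H](O)CC[C@](C)(O1)[C@]23O | intermediate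
28 | methanesulfonyl chloride | CS(=O)(=O)Cl | starting material
29 | 1β-methanesulfonate of 27 | CC1(C)O[C@@H]2[C@H](C(C)C)[C@@H](OC(=O)c4ccccc4)C[C@@]3(C)[C@H](OS(C)(=O)=O)CC[C@](C)(O1)[C@]23O | intermediate
30 | potassium C5 alkoxide of 29 (not isolated) | CC1(C)O[C@@H]2[C@H](C(C)C)[C@@H](OC(=O)c4ccccc4)C[C@@]3(C)[C@H](OS(C)(=O)=O)CC[C@](C)(O1)[C@]23[O-].[K+] | intermediate
31 | (E)-8-benzoyloxy-7-isopropyl-4,6-(isopropylidenedioxy)-4,10-dimethylcyclodec-1(10)-en-5-one | CC1(C)O[C@@H]2[C@H](C(C)C)[C@@H](OC(=O)c4ccccc4)C/C(C)=C/CC[C@](C)(O1)C2=O | intermediate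
32 | (E)-8-benzoyloxy-7-isopropyl-4,6-(isopropylidenedioxy)-4,10-dimethylcyclodec-1(10)-en-5-ol, hydroxyl syn to O4 and O6 | CC1(C)O[C@@H]2[C@H](C(C)C)[C@@H](OC(=O)c4ccccc4)C/C(C)=C/CC[C@](C)(O1)[C@H]2O | intermediate
33 | C5 methanesulfonate of 32 | CC1(C)O[C@@H]2[C@H](C(C)C)[C@@H](OC(=O)c4ccccc4)C/C(C)=C/CC[C@](C)(O1)[C@H]2OS(C)(=O)=O | intermediate
34 | (E)-8-benzoyloxy-4,6-dihydroxy-7-isopropyl-4,10-dimethylcyclodec-1(10)-en-5-yl methanesulfonate | O[C@@H]1[C@H](C(C)C)[C@@H](OC(=O)c2ccccc2)C/C(C)=C/CC[C@](C)(O)[C@H]1OS(C)(=O)=O | intermediate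
35 | acetic anhydride | CC(=O)OC(C)=O | starting material
36 | (E)-6-acetoxy-8-benzoyloxy-4-hydroxy-7-isopropyl-4,10-dimethylcyclodec-1(10)-en-5-yl methanesulfonate | CC(=O)O[C@@H]1[C@H](C(C)C)[C@@H](OC(=O)c2ccccc2)C/C(C)=C/CC[C@](C)(O)[C@H]1OS(C)(=O)=O | intermediate
37 | sodium C4 alkoxide of 36 (not isolated) | CC(=O)O[C@@H]1[C@H](C(C)C)[C@@H](OC(=O)c2ccccc2)C/C(C)=C/CC[C@](C)([O-])[C@H]1OS(C)(=O)=O.[Na+] | intermediate
38 | (1(10)E,4S,5R,6R,7R,8S)-6-acetoxy-8-benzoyloxy-4,5-epoxygermacr-1(10)-ene, CNP0112246.1 | CC(=O)O[C@@H]1[C@H](C(C)C)[C@@H](OC(=O)c2ccccc2)C/C(C)=C/CC[C@]2(C)O[C@H]12 | target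

**Step count and risks**

Total: 23 steps. Longest linear sequence: 23 steps (1 → 38); the route has no convergent branch.

Steps most likely to fail:

Step 19 (hydride addition to the bridged C5 ketone). The risk is poor facial selectivity if the bicyclic ketone also populates a conformer in which the carbocyclic loop no longer covers the inner face, together with slow reduction of a ketone flanked by two fully substituted carbons.

Step 23 (oxirane closure next to two esters). The risk is transfer of the acetyl group from O6 to the C4 alkoxide, after which the freed C6 alkoxide would close the 5,6-oxirane, or loss of an ester. The fallback runs from 34 to 38 and closes the oxirane before C6 carries an ester. The secondary C6 hydroxyl of 34 is silylated selectively (Et3SiCl, imidazole, DMF) to the silyl ether F1. KOtBu in THF at 0 °C should close the oxirane to the epoxy silyl ether F2. Buffered fluoride (Bu4NF, AcOH, THF) frees the C6 hydroxyl to give the epoxy alcohol F3, and acetylation (Ac2O, pyridine, DMAP) gives 38.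

Step 8 (osmylation of the C5=C6 alkene of 11). The risk is slow or incomplete osmate ester formation at an alkene flanked by three fully substituted carbons. The fallback runs from 9 to 12 and reverses the order of the two additions. Enone 9, in which C4 is still trigonal and the α face is less encumbered, is dihydroxylated first (OsO4 cat., N-methylmorpholine N-oxide, citric acid, tBuOH–H2O) to the keto diol F4. Methyllithium (excess, THF, −78 °C) is then added to the C4 carbonyl from the α face to give triol 12.

Further compounds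
F1 | step 23 | 6-O-triethylsilyl ether of 34 | CC[Si](CC)(CC)O[C@@H]1[C@H](C(C)C)[C@@H](OC(=O)c2ccccc2)C/C(C)=C/CC[C@](C)(O)[C@H]1OS(C)(=O)=O
F2 | step 23 | 8-benzoyloxy-4,5-epoxy-6-(triethylsilyloxy)germacr-1(10)-ene, configuration as in 38 | CC[Si](CC)(CC)O[C@@H]1[C@H](C(C)C)[C@@H](OC(=O)c2ccccc2)C/C(C)=C/CC[C@]2(C)O[C@H]12
F3 | step 23 | 8-benzoyloxy-4,5-epoxygermacr-1(10)-en-6-ol, configuration as in 38 | O[C@@H]1[C@H](C(C)C)[C@@H](OC(=O)c2ccccc2)C/C(C)=C/CC[C@]2(C)O[C@H]12
F4 | step 8 | 1β-benzyloxy-7,7-ethylenedioxy-5α,6α-dihydroxy-10β-methyl-trans-decalin-4-one | C[C@@]12CCC3(OCCO3)[C@H](O)[C@@]1(O)C(=O)CC[C@H]2OCc4ccccc4
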